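**Strategy.** Everything rests on disconnecting the quinone ring (C1, C2, C3, C4, C4a, C8a) into three pieces: a methoxy(aryl)carbene ligand on Cr(CO)5 built on the finished C5–C8 hydroquinone ring (supplies C4, C4a, C8a), one CO ligand (C1) and a terminal alkyne (C2, C3) that already carries the (S)-configured tiglate side chain. A Dötz benzannulation with oxidative work-up forms the C4–C3, C2–C1 and C1–C8a bonds and the 1,4-dione in one operation. It exploits the para oxygens on C1 and C4, the lone hydrogen on C3, and the identical oxygen substituents on C5 and C8, which make either alkyne orientation converge on the same quinone.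

Key step: step 7

Remark: the stereocenter of the target is read as (S) (alkannin series, tiglate E). The 1,4-dione drawn is one of the rapidly interconverting naphthazarin tautomers, so no separate step is needed to place the side chain on the quinone ring.

**Route**

Step 1
Reactants: 1 hydroquinone
Product: 2 1,4-bis(methoxymethoxy)benzene
Conditions: MOMCl (2.5 equiv), i-Pr2NEt (3 equiv), CH2Cl2, 0 °C → rt
Reagents that add atoms: chloromethyl methyl ether (MOMCl), COCCl
Why: Double O-alkylation of the phenols by the reactive α-chloro ether (Williamson-type acetal formation) should give the bis-acetal, whose groups direct ortho-lithiation, survive organolithium and carbene chemistry and leave under mild acid at the end.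

Step 2
Reactants: 2 1,4-bis(methoxymethoxy)benzene
Product: 5 pentacarbonyl{[2,5-bis(methoxymethoxy)phenyl](methoxy)methylidene}chromium, via aryllithium 3 (not isolated), via lithium acylchromate 4 (not isolated)
Conditions: n-BuLi, TMEDA, THF, 0 °C; Cr(CO)6, 0 °C → rt; then Me3OBF4, CH2Cl2, 0 °C
Reagents that add atoms: chromium hexacarbonyl, [C-]#[O+].[C-]#[O+].[C-]#[O+].[C-]#[O+].[C-]#[O+].[C-]#[O+].[Cr]; trimethyloxonium tetrafluoroborate, C[O+](C)C.F[B-](F)(F)F
Why: Fischer carbene synthesis: acetal-directed ortho-lithiation (all four ring positions are equivalent) gives 3, which adds to a CO ligand of Cr(CO)6 to give acylate 4, and hard O-methylation of 4 should give the methoxycarbene complex 5.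

Step 3
Reactants: 6 3-(trimethylsilyl)propynal; 7 allyltributylstannane
Product: 8 (S)-1-(trimethylsilyl)hex-5-en-1-yn-3-ol
Conditions: (S)-BINOL (10 mol %), Ti(OiPr)4 (10 mol %), 4 Å MS, CH2Cl2, −20 °C; aq NaHCO3
Reagents that add atoms: none
Why: Keck asymmetric allylation: the chiral Lewis acid from (S)-BINOL and Ti(OiPr)4 binds the ynal and exposes one carbonyl face to the allylstannane, and with the facial sense established for this catalyst (alkynyl outranking the allyl CH2) the (S)-carbinol is expected.

Step 4
Reactants: 8 (S)-1-(trimethylsilyl)hex-5-en-1-yn-3-ol; 9 2-methylbut-2-ene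
Product: 10 (S)-6-methyl-1-(trimethylsilyl)hept-5-en-1-yn-3-ol
Conditions: second-generation Grubbs catalyst RuCl2(=CHPh)(H2IMes)(PCy3) (5 mol %), 2-methylbut-2-ene/CH2Cl2, 40 °C, sealed tube
Reagents that add atoms: none
Why: Olefin cross-metathesis with excess 2-methylbut-2-ene should exchange the terminal =CH2 for =C(CH3)2 with loss of propene, while the silyl-capped internal alkyne is too hindered to enter enyne metathesis and the carbinol center is untouched.

Step 5
Reactants: 10 (S)-6-methyl-1-(trimethylsilyl)hept-5-en-1-yn-3-ol
Product: 11 (S)-6-methylhept-5-en-1-yn-3-ol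
Conditions: K2CO3 (cat.), MeOH, rt; careful concentration (volatile)
Reagents that add atoms: none
Why: Methoxide-catalyzed protodesilylation of the alkynyl C–Si bond should free the terminal alkyne without touching the alcohol, the olefin or the stereocenter.

Step 6
Reactants: 11 (S)-6-methylhept-5-en-1-yn-3-ol; 12 tiglic acid [(E)-2-methylbut-2-enoic acid]
Product: 14 (S)-6-methylhept-5-en-1-yn-3-yl (E)-2-methylbut-2-enoate, via O-acylisourea 13 (not isolated)
Conditions: DCC, DMAP (cat.), CH2Cl2, 0 °C → rt
Reagents that add atoms: none
Why: Steglich esterification acylates the oxygen with no bond to the stereocenter broken (retention), and carbodiimide activation avoids the base-induced vinylketene pathway of the acid chloride that would deconjugate or isomerize the E-olefin.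

Step 7
Reactants: 5 pentacarbonyl{[2,5-bis(methoxymethoxy)phenyl](methoxy)methylidene}chromium; 14 (S)-6-methylhept-5-en-1-yn-3-yl (E)-2-methylbut-2-enoate
Product: 16 (1S)-1-[5,8-bis(methoxymethoxy)-1,4-dioxo-1,4-dihydronaphthalen-2-yl]-4-methylpent-3-enyl (E)-2-methylbut-2-enoate, via naphthol Cr(CO)3 complex 15 (not isolated)
Conditions: THF (0.05 M), 50 °C, Ar; then (NH4)2Ce(NO3)6, MeCN/H2O, 0 °C
Reagents that add atoms: water, O
Why: Dötz benzannulation: loss of one CO from 5 and alkyne insertion with the substituted carbon away from the carbene carbon gives an η3-vinylcarbene (new C4–C3 bond), CO insertion gives an η4-vinylketene (new C2–C1 bond), and 6π-electrocyclization onto the only free ortho carbon of the aryl ring (new C1–C8a bond) followed by enolization gives naphthol complex 15, which (NH4)2Ce(NO3)6 oxidizes in the same flask to quinone 16, water attacking C4 and the C4 methoxy group leaving as methanol. The closest known reaction type is the benzannulation of aryl(methoxy)carbene complexes of Cr(CO)5 with terminal alkynes bearing a propargylic oxygen substituent, followed by oxidative work-up to the 1,4-naphthoquinone. The single ring formed is closed by a formal [3+2+1] assembly of carbene carbon, alkyne and CO whose final event is the 6π-electrocyclic C1–C8a closure. No stereocenter is created: the propargylic center is a spectator with none of its bonds broken, and the planar chirality of 15 disappears on decomplexation. The step needs phenol formation rather than indene, cyclobutenone or olefin-trapping products, which the methoxy(aryl)carbene in THF at moderate temperature favors and which the 1,5-relation of alkyne and trisubstituted olefin secures, since trapping of the vinylcarbene would require a bicyclo[2.1.0]pentane. Alkyne insertion normally places the substituent next to the CO-derived carbon, and because the substituents on C5 and C8 are identical even the opposite orientation would give the same quinone 16.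

Step 8
Reactants: 16 (1S)-1-[5,8-bis(methoxymethoxy)-1,4-dioxo-1,4-dihydronaphthalen-2-yl]-4-methylpent-3-enyl (E)-2-methylbut-2-enoate
Product: 17 (1S)-1-(5,8-dihydroxy-1,4-dioxo-1,4-dihydronaphthalen-2-yl)-4-methylpent-3-enyl (E)-2-methylbut-2-enoate (alkannin tiglate, the target)
Conditions: 3 M aq HCl, THF, rt, dark
Reagents that add atoms: none
Why: Acid-catalyzed acetal hydrolysis should be fast because each peri carbonyl makes the aryl oxygen a good leaving group and hydrogen-bonds the liberated phenol, while the ester, the trisubstituted olefin and the stereocenter tolerate dilute acid at rt and no free benzylic hydroxyl is present to cyclize onto the olefin.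

**Compound list**

1 | hydroquinone | Oc1ccc(O)cc1 | starting material
2 | 1,4-bis(methoxymethoxy)benzene | COCOc1ccc(OCOC)cc1 | intermediate
3 | [2,5-bis(methoxymethoxy)phenyl]lithium | [Li]c1cc(OCOC)ccc1OCOC | intermediate (not isolated)
4 | lithium pentacarbonyl[2,5-bis(methoxymethoxy)benzoyl]chromate | [Li+].[O-]C(=[Cr])c1cc(OCOC)ccc1OCOC.[C-]#[O+].[C-]#[O+].[C-]#[O+].[C-]#[O+].[C-]#[O+] | intermediate (not isolated)
5 | pentacarbonyl{[2,5-bis(methoxymethoxy)phenyl](methoxy)methylidene}chromium | COC(=[Cr])c1cc(OCOC)ccc1OCOC.[C-]#[O+].[C-]#[O+].[C-]#[O+].[C-]#[O+].[C-]#[O+] | intermediate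
6 | 3-(trimethylsilyl)propynal | C[Si](C)(C)C#CC=O | starting material
7 | allyltributylstannane | C=CC[Sn](CCCC)(CCCC)CCCC | starting material
8 | (S)-1-(trimethylsilyl)hex-5-en-1-yn-3-ol | O[C@@H](CC=C)C#C[Si](C)(C)C | intermediate
9 | 2-methylbut-2-ene | CC=C(C)C | starting material
10 | (S)-6-methyl-1-(trimethylsilyl)hept-5-en-1-yn-3-ol | O[C@@H](CC=C(C)C)C#C[Si](C)(C)C | intermediate
11 | (S)-6-methylhept-5-en-1-yn-3-ol | O[C@@H](CC=C(C)C)C#C | intermediate
12 | tiglic acid, (E)-2-methylbut-2-enoic acid | C/C=C(\C)C(=O)O | starting material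
13 | O-[(E)-2-methylbut-2-enoyl]-N,N'-dicyclohexylisourea | C/C=C(\C)C(=O)OC(=NC1CCCCC1)NC1CCCCC1 | intermediate (not isolated)
14 | (S)-6-methylhept-5-en-1-yn-3-yl (E)-2-methylbut-2-enoate | C/C=C(\C)C(=O)O[C@@H](CC=C(C)C)C#C | intermediate
15 | tricarbonyl{η6-4-methoxy-5,8-bis(methoxymethoxy)-2-[(1S)-4-methyl-1-[(E)-2-methylbut-2-enoyloxy]pent-3-enyl]naphthalen-1-ol}chromium | C/C=C(\C)C(=O)O[C@@H](CC=C(C)C)c1cc(OC)c2c(OCOC)ccc(OCOC)c2c1O.[Cr].[C-]#[O+].[C-]#[O+].[C-]#[O+] | intermediate (not isolated)
16 | (1S)-1-[5,8-bis(methoxymethoxy)-1,4-dioxo-1,4-dihydronaphthalen-2-yl]-4-methylpent-3-enyl (E)-2-methylbut-2-enoate | C/C=C(\C)C(=O)O[C@@H](CC=C(C)C)C1=CC(=O)c2c(OCOC)ccc(OCOC)c2C1=O | intermediate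
17 | (1S)-1-(5,8-dihydroxy-1,4-dioxo-1,4-dihydronaphthalen-2-yl)-4-methylpent-3-enyl (E)-2-methylbut-2-enoate | C/C=C(\C)C(=O)O[C@@H](CC=C(C)C)C1=CC(=O)c2c(O)ccc(O)c2C1=O | target

**Summary**

Total step count: 8. Longest linear sequence: 6 steps (steps 3, 4, 5, 6, 7, 8 from aldehyde 6); the arene branch (steps 1, 2) joins at step 7.

Steps most likely to fail:

1. Step 7. The benzylic tiglate may be lost at the stage of the electron-rich, chromium-bound 2-(1-acyloxyalkyl)-1-naphthol 15, by ionization or elimination toward a quinone methide or by acyl shift to the neighbouring naphthol oxygen, before the oxidant arrives. The fallback carries the side-chain oxygen through the annulation as a silyl ether and acylates last. It sets out from 11: TBSCl and imidazole in DMF should give (S)-tert-butyl(dimethyl)[(6-methylhept-5-en-1-yn-3-yl)oxy]silane F1. F1 and 5 under the conditions of step 7 should give the silyl-protected naphthol Cr(CO)3 complex F2 (not isolated) and, after (NH4)2Ce(NO3)6, the silyl-protected bis(methoxymethoxy)quinone F3. 3 M aq HCl in THF/MeOH should remove the silyl group and both acetals to give alkannin F4. F4 with 12, DCC and catalytic DMAP in CH2Cl2 at 0 °C should be acylated only at the side-chain hydroxyl, because the two naphthazarin hydroxyls are locked in hydrogen bonds to the quinone carbonyls; this comes back to the route at 17.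

2. Step 8. Hydrolysis of the second acetal may be slow and force long acid exposure, with solvolysis at the benzylic C–O bond of the tiglate (loss of the ester or of configuration) or acid-mediated addition to the trisubstituted olefin. The fallback unmasks oxidatively instead of hydrolytically. It sets out from 16: AgO in 6 M HNO3/dioxane at rt for a few minutes should dealkylate the 5,8-dioxygenated ring oxidatively to the side-chain-bearing naphthalene-1,4,5,8-tetrone F5, which is reduced during work-up with aqueous Na2S2O4 to the naphthazarin, coming back to the route at 17.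

3. Step 4. The ruthenium alkylidene may be captured by the alkyne (enyne metathesis, catalyst death), or exchange of the terminal olefin may stay incomplete. The fallback builds the isopropylidene group without metathesis and sets out from 8: TBSCl and imidazole should give the silyl ether of 8, F6. OsO4 (cat.), NaIO4 and 2,6-lutidine in dioxane/water should cleave the terminal olefin to (S)-3-(tert-butyldimethylsilyloxy)-5-(trimethylsilyl)pent-4-ynal F7. Wittig reaction with the ylide from isopropyltriphenylphosphonium iodide and n-BuLi (THF, −78 → 0 °C) should give the doubly silylated trisubstituted olefin F8. TBAF in THF should remove the O-silyl and the C-silyl group together, coming back to the route at 11 (steps 4 and 5 are replaced).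

**Further compounds**

F1 | step 7 | (S)-tert-butyl(dimethyl)[(6-methylhept-5-en-1-yn-3-yl)oxy]silane | CC(C)(C)[Si](C)(C)O[C@@H](CC=C(C)C)C#C
F2 | step 7 | tricarbonyl{η6-2-[(1S)-1-(tert-butyldimethylsilyloxy)-4-methylpent-3-enyl]-4-methoxy-5,8-bis(methoxymethoxy)naphthalen-1-ol}chromium | CC(C)(C)[Si](C)(C)O[C@@H](CC=C(C)C)c1cc(OC)c2c(OCOC)ccc(OCOC)c2c1O.[Cr].[C-]#[O+].[C-]#[O+].[C-]#[O+]
F3 | step 7 | 2-[(1S)-1-(tert-butyldimethylsilyloxy)-4-methylpent-3-enyl]-5,8-bis(methoxymethoxy)naphthalene-1,4-dione | CC(C)(C)[Si](C)(C)O[C@@H](CC=C(C)C)C1=CC(=O)c2c(OCOC)ccc(OCOC)c2C1=O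
F4 | step 7 | alkannin, 5,8-dihydroxy-2-[(1S)-1-hydroxy-4-methylpent-3-enyl]naphthalene-1,4-dione | O[C@@H](CC=C(C)C)C1=CC(=O)c2c(O)ccc(O)c2C1=O
F5 | step 8 | (1S)-4-methyl-1-(1,4,5,8-tetraoxo-1,4,5,8-tetrahydronaphthalen-2-yl)pent-3-enyl (E)-2-methylbut-2-enoate | C/C=C(\C)C(=O)O[C@@H](CC=C(C)C)C1=CC(=O)C2=C(C1=O)C(=O)C=CC2=O
F6 | step 4 | (S)-tert-butyl(dimethyl){[1-(trimethylsilyl)hex-5-en-1-yn-3-yl]oxy}silane | CC(C)(C)[Si](C)(C)O[C@@H](CC=C)C#C[Si](C)(C)C
F7 | step 4 | (S)-3-(tert-butyldimethylsilyloxy)-5-(trimethylsilyl)pent-4-ynal | CC(C)(C)[Si](C)(C)O[C@@H](CC=O)C#C[Si](C)(C)C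
F8 | step 4 | (S)-tert-butyl(dimethyl){[6-methyl-1-(trimethylsilyl)hept-5-en-1-yn-3-yl]oxy}silane | CC(C)(C)[Si](C)(C)O[C@@H](CC=C(C)C)C#C[Si](C)(C)C
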